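**Plan**

- Feature used: ring B is a catechol (oxygens on C3' and C4') whose other two substituted carbons, C1' and C6', are ortho to each other and carry carbon groups (C2 of the flavanone and C8'' of the flavone). This 1,2-dioxy-4,5-dicarbon benzene maps onto a 2,3-dioxybutadiene plus a disubstituted alkyne.
- Retrosynthetic cuts, in order: O1–C2 (SN2 etherification), C2–C3 (aldol), C1'–C2' and C5'–C6' of ring B ([4+2] and dehydrogenation), C8''–C(sp) (Sonogashira), back to luteolin.
- Forward: luteolin → benzyl-protected 8-iodide → 3-(flavon-8-yl)propynal → ring B built on the alkyne → aldol with a phloroacetophenone silyl enol ether joins ring A → pyranone ring C closes last.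
- Stereochemistry: C2 is the only stereocentre. A catalyst-controlled aldol addition to the Si face of the aldehyde sets it as the (S)-carbinol, and the Mitsunobu ring closure inverts it to (2R).
- Protection: benzyl on the six phenols outside ring B, TBS on the ring-B catechol (delivered by the diene); fluoride, then hydrogenolysis, at the end.

Key step: step 6

Assumption: the C6'–C8'' biaryl axis has no descriptor in the target structure, so it is treated as unassigned; compound 10 and later compounds are expected as rotamer mixtures about this tri-ortho-substituted axis, and only C2 is controlled.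

**Route**

Step 1
Reactants: 1 luteolin
Product: 2 5,7,3',4'-tetra-O-benzylluteolin
Conditions: BnBr (6 equiv), K2CO3, DMF, 80 °C
Reagents that add atoms: benzyl bromide BrCc1ccccc1
Why: Williamson etherification of all four phenols; heating with excess reagent should also alkylate the chelated 5-OH, which must be capped so that the later iodination goes to C8 and not C6.

Step 2
Reactants: 2 5,7,3',4'-tetra-O-benzylluteolin
Product: 3 8-iodo-5,7,3',4'-tetra-O-benzylluteolin
Conditions: NIS (1.1 equiv), TFA (cat.), MeCN–CH2Cl2, 0 °C → rt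
Reagents that add atoms: N-iodosuccinimide O=C1CCC(=O)N1I
Why: Electrophilic aromatic iodination; in 5,7-dialkoxyflavones C8 (ortho to O1 and the 7-oxygen, para to the 5-oxygen) is the most nucleophilic and least hindered position, whereas C6 lies between two benzyloxy groups.

Step 3
Reactants: 3 8-iodo-5,7,3',4'-tetra-O-benzylluteolin; 4 propargyl alcohol
Product: 5 8-(3-hydroxyprop-1-yn-1-yl)-5,7,3',4'-tetra-O-benzylluteolin
Conditions: Pd(PPh3)2Cl2 (5 mol%), CuI (10 mol%), Et3N, DMF, 60 °C
Reagents that add atoms: none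
Why: Sonogashira coupling; oxidative addition of the aryl iodide to zerovalent palladium and transfer of the copper acetylide tolerate the two ortho substituents because the incoming carbon is sp-hybridised and linear.

Step 4
Reactants: 5 8-(3-hydroxyprop-1-yn-1-yl)-5,7,3',4'-tetra-O-benzylluteolin
Product: 6 3-(5,7,3',4'-tetra-O-benzylluteolin-8-yl)prop-2-ynal
Conditions: MnO2 (activated, excess), CH2Cl2, rt
Reagents that add atoms: none
Why: Selective MnO2 oxidation of a propargylic alcohol to the arylpropynal, without over-oxidation and without touching the benzyl ethers or the chromone.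

Step 5
Reactants: 7 2,3-butanedione
Product: 8 2,3-bis(tert-butyldimethylsilyloxy)buta-1,3-diene
Conditions: TBSOTf (2.2 equiv), Et3N, CH2Cl2, 0 °C → rt
Reagents that add atoms: tert-butyldimethylsilyl trifluoromethanesulfonate CC(C)(C)[Si](C)(C)OS(=O)(=O)C(F)(F)F
Why: Twofold soft enolisation and O-silylation of the 1,2-diketone; only the methyl groups can enolise, so the symmetric 2,3-dioxygenated diene is the only product.

Step 6
Reactants: 6 3-(5,7,3',4'-tetra-O-benzylluteolin-8-yl)prop-2-ynal; 8 2,3-bis(tert-butyldimethylsilyloxy)buta-1,3-diene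
Product: 10 2-(5,7,3',4'-tetra-O-benzylluteolin-8-yl)-4,5-bis(tert-butyldimethylsilyloxy)benzaldehyde, via cyclohexa-1,4-diene cycloadduct 9 (not isolated)
Conditions: 8 (3 equiv), BHT (cat.), toluene, 110 °C, sealed tube; excess 8 removed in vacuo; then DDQ (1.1 equiv), toluene, 0 °C → rt
Reagents that add atoms: none
Why: The HOMO of the electron-rich diene 8 and the LUMO of the formyl-conjugated alkyne of 6 combine in a concerted, suprafacial normal-demand [4+2] cycloaddition that forms C1'–C2' and C5'–C6' together and gives the cyclohexa-1,4-diene bis(silyl enol ether) 9. DDQ then removes hydride from a doubly allylic CH2 of 9 (the cation is stabilised by the silyloxy group) and proton loss aromatises the ring with both O–Si bonds retained. The closest known reaction type is the Diels–Alder benzannulation of 2,3-bis(trimethylsilyloxy)butadiene with acetylenic esters and aldehydes followed by dehydrogenation to catechol derivatives. Ring B closes by intermolecular [4+2] cycloaddition, both ring bonds forming in one event, and no stereocentre is created. The step needs chemoselectivity for the C≡C bond, which the substrate secures because the flavone C2''=C3'' bond is a trisubstituted vinylogous ester and the absence of a Lewis acid disfavours hetero-cycloaddition at the aldehyde; regiochemistry does not arise because 8 is symmetric. The linear alkyne keeps the crowded C8'' away from the bond-forming termini, so the hindered aryl–aryl bond of the target is already in place as the aryl–alkyne bond from step 3.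

Step 7
Reactants: 11 2,4,6-trihydroxyacetophenone
Product: 12 1-[2,4-bis(benzyloxy)-6-hydroxyphenyl]ethan-1-one
Conditions: BnBr (2.1 equiv), K2CO3, DMF, rt
Reagents that add atoms: benzyl bromide BrCc1ccccc1
Why: Williamson etherification with limited reagent; after the first ortho and the para hydroxyl are benzylated, the remaining ortho hydroxyl is hydrogen-bonded to the ketone and stays free for the later ring closure.

Step 8
Reactants: 12 1-[2,4-bis(benzyloxy)-6-hydroxyphenyl]ethan-1-one
Product: 13 {1-[2,4-bis(benzyloxy)-6-(trimethylsilyloxy)phenyl]vinyloxy}trimethylsilane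
Conditions: TMSOTf (2.3 equiv), Et3N, CH2Cl2, 0 °C; used crude
Reagents that add atoms: trimethylsilyl trifluoromethanesulfonate C[Si](C)(C)OS(=O)(=O)C(F)(F)F
Why: Soft enolisation gives the silyl enol ether of the methyl ketone and silylates the phenol at the same time, which masks it during the aldol and lets it reappear on aqueous work-up without a separate deprotection.

Step 9
Reactants: 10 2-(5,7,3',4'-tetra-O-benzylluteolin-8-yl)-4,5-bis(tert-butyldimethylsilyloxy)benzaldehyde; 13 {1-[2,4-bis(benzyloxy)-6-(trimethylsilyloxy)phenyl]vinyloxy}trimethylsilane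
Product: 15 (3S)-1-[2,4-bis(benzyloxy)-6-hydroxyphenyl]-3-hydroxy-3-[2-(5,7,3',4'-tetra-O-benzylluteolin-8-yl)-4,5-bis(tert-butyldimethylsilyloxy)phenyl]propan-1-one, via trichlorosilyl aldolate 14 (not isolated)
Conditions: SiCl4 (1.5 equiv), chiral bisphosphoramide from N,N'-dimethyl-1,1'-binaphthyl-2,2'-diamine with a pentane-1,5-diyl tether (10 mol%; the antipode that directs Si-face addition, assigned beforehand on a 2-arylbenzaldehyde model by MTPA ester analysis), i-Pr2NEt (cat.), CH2Cl2, −78 °C; then cold sat. aq. NaHCO3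
Reagents that add atoms: none
Why: Lewis-base-catalysed Mukaiyama aldol in which the phosphoramide ionises SiCl4 to a chiral cationic trichlorosilyl Lewis acid that binds the aromatic aldehyde and shields its Re face, so the unsubstituted terminus of 13 adds to the Si face through an open transition state and sets the carbinol carbon as (S); the O–SiCl3 group and the aryl trimethylsilyl ether of 14 are hydrolysed on the buffered work-up.

Step 10
Reactants: 15 (3S)-β-hydroxy ketone
Product: 16 (2R)-5,7-bis(benzyloxy)-2-[2-(5,7,3',4'-tetra-O-benzylluteolin-8-yl)-4,5-bis(tert-butyldimethylsilyloxy)phenyl]chroman-4-one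
Conditions: PPh3, DIAD, toluene, 0 °C
Reagents that add atoms: none
Why: Intramolecular Mitsunobu etherification; the ketone-chelated phenol displaces the oxyphosphonium group of the benzylic carbinol in a 6-exo-tet SN2 closure with inversion, turning the (S)-carbinol into the (2R) stereocentre, and the low temperature and non-polar solvent are chosen to hold back ionisation and β-elimination.

Step 11
Reactants: 16 (2R)-bis(silyl) hexabenzyl flavanone
Product: 17 (2R)-5,7-bis(benzyloxy)-2-[4,5-dihydroxy-2-(5,7,3',4'-tetra-O-benzylluteolin-8-yl)phenyl]chroman-4-one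
Conditions: Et3N·3HF, THF, rt
Reagents that add atoms: none
Why: Fluoride cleavage of the two aryl silyl ethers with a slightly acidic fluoride source, which avoids the phenoxide-mediated ring opening to the chalcone that would racemise a flavanone carrying a free 4'-hydroxyl.

Step 12
Reactants: 17 (2R)-hexabenzyl flavanone–flavone
Product: 18 (2R)-5,7-dihydroxy-2-[4,5-dihydroxy-2-(luteolin-8-yl)phenyl]chroman-4-one (CNP0228504.1)
Conditions: H2 (1 atm), Pd/C (10%), THF–MeOH, rt
Reagents that add atoms: none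
Why: Hydrogenolysis of the six aryl benzyl ethers under neutral conditions, which should leave the C2 stereocentre, the chromone C2''=C3'' bond and both carbonyl groups untouched at atmospheric pressure with monitoring.

**Compound list**

1 | luteolin | O=c1cc(-c2ccc(O)c(O)c2)oc2cc(O)cc(O)c12 | starting material
2 | 5,7,3',4'-tetra-O-benzylluteolin | O=c1cc(-c2ccc(OCc3ccccc3)c(OCc3ccccc3)c2)oc2cc(OCc3ccccc3)cc(OCc3ccccc3)c12 | intermediate
3 | 8-iodo-5,7,3',4'-tetra-O-benzylluteolin | Ic1c(OCc2ccccc2)cc(OCc2ccccc2)c2c(=O)cc(-c3ccc(OCc4ccccc4)c(OCc4ccccc4)c3)oc12 | intermediate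
4 | propargyl alcohol | C#CCO | starting material
5 | 8-(3-hydroxyprop-1-yn-1-yl)-5,7,3',4'-tetra-O-benzylluteolin | OCC#Cc1c(OCc2ccccc2)cc(OCc2ccccc2)c2c(=O)cc(-c3ccc(OCc4ccccc4)c(OCc4ccccc4)c3)oc12 | intermediate
6 | 3-(5,7,3',4'-tetra-O-benzylluteolin-8-yl)prop-2-ynal | O=CC#Cc1c(OCc2ccccc2)cc(OCc2ccccc2)c2c(=O)cc(-c3ccc(OCc4ccccc4)c(OCc4ccccc4)c3)oc12 | intermediate
7 | 2,3-butanedione | CC(=O)C(C)=O | starting material
8 | 2,3-bis(tert-butyldimethylsilyloxy)buta-1,3-diene | C=C(O[Si](C)(C)C(C)(C)C)C(=C)O[Si](C)(C)C(C)(C)C | intermediate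
9 | 2-(5,7,3',4'-tetra-O-benzylluteolin-8-yl)-4,5-bis(tert-butyldimethylsilyloxy)cyclohexa-1,4-diene-1-carbaldehyde | O=CC1=C(c2c(OCc3ccccc3)cc(OCc3ccccc3)c3c(=O)cc(-c4ccc(OCc5ccccc5)c(OCc5ccccc5)c4)oc23)CC(O[Si](C)(C)C(C)(C)C)=C(O[Si](C)(C)C(C)(C)C)C1 | intermediate (not isolated)
10 | 2-(5,7,3',4'-tetra-O-benzylluteolin-8-yl)-4,5-bis(tert-butyldimethylsilyloxy)benzaldehyde | O=Cc1cc(O[Si](C)(C)C(C)(C)C)c(O[Si](C)(C)C(C)(C)C)cc1-c1c(OCc2ccccc2)cc(OCc2ccccc2)c2c(=O)cc(-c3ccc(OCc4ccccc4)c(OCc4ccccc4)c3)oc12 | intermediate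
11 | 2,4,6-trihydroxyacetophenone | CC(=O)c1c(O)cc(O)cc1O | starting material
12 | 1-[2,4-bis(benzyloxy)-6-hydroxyphenyl]ethan-1-one | CC(=O)c1c(O)cc(OCc2ccccc2)cc1OCc1ccccc1 | intermediate
13 | {1-[2,4-bis(benzyloxy)-6-(trimethylsilyloxy)phenyl]vinyloxy}trimethylsilane | C=C(O[Si](C)(C)C)c1c(O[Si](C)(C)C)cc(OCc2ccccc2)cc1OCc1ccccc1 | intermediate
14 | (3S)-trichlorosilyl aldolate of 15 with the ring-A phenol as its trimethylsilyl ether | O=C(C[C@H](O[Si](Cl)(Cl)Cl)c1cc(O[Si](C)(C)C(C)(C)C)c(O[Si](C)(C)C(C)(C)C)cc1-c1c(OCc2ccccc2)cc(OCc2ccccc2)c2c(=O)cc(-c3ccc(OCc4ccccc4)c(OCc4ccccc4)c3)oc12)c1c(O[Si](C)(C)C)cc(OCc2ccccc2)cc1OCc1ccccc1 | intermediate (not isolated)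
15 | (3S)-1-[2,4-bis(benzyloxy)-6-hydroxyphenyl]-3-hydroxy-3-[2-(5,7,3',4'-tetra-O-benzylluteolin-8-yl)-4,5-bis(tert-butyldimethylsilyloxy)phenyl]propan-1-one | O=C(C[C@H](O)c1cc(O[Si](C)(C)C(C)(C)C)c(O[Si](C)(C)C(C)(C)C)cc1-c1c(OCc2ccccc2)cc(OCc2ccccc2)c2c(=O)cc(-c3ccc(OCc4ccccc4)c(OCc4ccccc4)c3)oc12)c1c(O)cc(OCc2ccccc2)cc1OCc1ccccc1 | intermediate
16 | (2R)-5,7-bis(benzyloxy)-2-[2-(5,7,3',4'-tetra-O-benzylluteolin-8-yl)-4,5-bis(tert-butyldimethylsilyloxy)phenyl]chroman-4-one | O=C1C[C@H](c2cc(O[Si](C)(C)C(C)(C)C)c(O[Si](C)(C)C(C)(C)C)cc2-c2c(OCc3ccccc3)cc(OCc3ccccc3)c3c(=O)cc(-c4ccc(OCc5ccccc5)c(OCc5ccccc5)c4)oc23)Oc2cc(OCc3ccccc3)cc(OCc3ccccc3)c21 | intermediate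
17 | (2R)-5,7-bis(benzyloxy)-2-[4,5-dihydroxy-2-(5,7,3',4'-tetra-O-benzylluteolin-8-yl)phenyl]chroman-4-one | O=C1C[C@H](c2cc(O)c(O)cc2-c2c(OCc3ccccc3)cc(OCc3ccccc3)c3c(=O)cc(-c4ccc(OCc5ccccc5)c(OCc5ccccc5)c4)oc23)Oc2cc(OCc3ccccc3)cc(OCc3ccccc3)c21 | intermediate
18 | (2R)-5,7-dihydroxy-2-[4,5-dihydroxy-2-(luteolin-8-yl)phenyl]chroman-4-one (CNP0228504.1) | O=C1C[C@H](c2cc(O)c(O)cc2-c2c(O)cc(O)c3c(=O)cc(-c4ccc(O)c(O)c4)oc23)Oc2cc(O)cc(O)c21 | target

**Step count and risks**

Total steps: 12. Longest linear sequence: 9 steps (1 → 18 through steps 1, 2, 3, 4, 6, 9, 10, 11, 12). Steps 5, 7 and 8 prepare the diene and the ring-A partner.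

Steps most likely to fail:

1. Step 6 (cycloaddition and dehydrogenation). The bulky bis(silyloxy) diene may react too slowly with the aryl-conjugated ynal, so that thermal decomposition of the diene or hetero-cycloaddition at the aldehyde competes, and a silyl group may be lost during the DDQ oxidation. Fallback: the aryl–aryl bond is made directly by cross-coupling, setting out from iodide 3 and returning at aldehyde 10. Commercial 6-bromoveratraldehyde is demethylated with BBr3 in CH2Cl2 to 2-bromo-4,5-dihydroxybenzaldehyde F1. Silylation with TBSCl and imidazole in DMF gives 2-bromo-4,5-bis(tert-butyldimethylsilyloxy)benzaldehyde F2. Miyaura borylation (bis(pinacolato)diboron, Pd(dppf)Cl2, KOAc, dioxane, 80 °C) gives 4,5-bis(tert-butyldimethylsilyloxy)-2-(4,4,5,5-tetramethyl-1,3,2-dioxaborolan-2-yl)benzaldehyde F3. Suzuki–Miyaura coupling of F3 with 3 (Pd(OAc)2, 2-dicyclohexylphosphino-2',6'-dimethoxybiphenyl, anhydrous K3PO4, toluene, 90 °C) should give 10; any silyl ether lost to the base is restored with TBSCl and imidazole.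

2. Step 9 (enantioselective aldol). The basic pyranone carbonyl may sequester the chiral silicon Lewis acid, addition to the hindered electron-rich aldehyde may be slow, and facial selectivity may be poor because the aldehyde reacts as slowly interconverting rotamers, one of which is mismatched. Fallback: the stereocentre is set in the C–O bond-forming event, setting out from aldehyde 10 (with ketone 12 as ring-A source) and returning at flavanone 16. The lithium dianion of 12 (LiHMDS, THF, −78 °C) is C-acylated with di-tert-butyl dicarbonate to tert-butyl 3-[2,4-bis(benzyloxy)-6-hydroxyphenyl]-3-oxopropanoate F4. Knoevenagel condensation of F4 with 10 (piperidine, AcOH, toluene, molecular sieves) gives the alkylidene β-keto ester F5. A cinchona-alkaloid thiourea (the quinine- or quinidine-derived pseudoenantiomer that leads to 2R; toluene, −25 °C) catalyses the intramolecular oxa-Michael addition to tert-butyl (2R)-4-oxochromane-3-carboxylate F6. p-TsOH in toluene at 80 °C then removes the tert-butyl ester with decarboxylation to give 16.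

3. Step 10 (Mitsunobu closure). The oxyphosphonium intermediate may undergo β-elimination to the chalcone, which recloses without stereocontrol, and partial ionisation at the silyloxy-activated benzylic carbon may erode the inversion. Fallback: ring closure under thermodynamic control followed by separation of enantiomers, setting out from 15 and returning at 16. Acid-catalysed dehydration of 15 (p-TsOH cat., toluene, 50 °C) gives the (E)-2'-hydroxychalcone F7. NaOAc in EtOH at 70 °C cyclises F7 to the racemic flavanone F8. Preparative chromatography of F8 on a polysaccharide chiral stationary phase supplies the (2R)-enantiomer 16, and the (2S)-enantiomer is returned to the NaOAc conditions, where it racemises through the chalcone and can be recycled.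

Further compounds
F1 | step 6 | 2-bromo-4,5-dihydroxybenzaldehyde | O=Cc1cc(O)c(O)cc1Br
F2 | step 6 | 2-bromo-4,5-bis(tert-butyldimethylsilyloxy)benzaldehyde | O=Cc1cc(O[Si](C)(C)C(C)(C)C)c(O[Si](C)(C)C(C)(C)C)cc1Br
F3 | step 6 | 4,5-bis(tert-butyldimethylsilyloxy)-2-(4,4,5,5-tetramethyl-1,3,2-dioxaborolan-2-yl)benzaldehyde | O=Cc1cc(O[Si](C)(C)C(C)(C)C)c(O[Si](C)(C)C(C)(C)C)cc1B1OC(C)(C)C(C)(C)O1
F4 | step 9 | tert-butyl 3-[2,4-bis(benzyloxy)-6-hydroxyphenyl]-3-oxopropanoate | CC(C)(C)OC(=O)CC(=O)c1c(O)cc(OCc2ccccc2)cc1OCc1ccccc1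
F5 | step 9 | tert-butyl 2-[2,4-bis(benzyloxy)-6-hydroxybenzoyl]-3-[2-(5,7,3',4'-tetra-O-benzylluteolin-8-yl)-4,5-bis(tert-butyldimethylsilyloxy)phenyl]acrylate (alkene geometry not defined) | CC(C)(C)OC(=O)C(=Cc1cc(O[Si](C)(C)C(C)(C)C)c(O[Si](C)(C)C(C)(C)C)cc1-c1c(OCc2ccccc2)cc(OCc2ccccc2)c2c(=O)cc(-c3ccc(OCc4ccccc4)c(OCc4ccccc4)c3)oc12)C(=O)c1c(O)cc(OCc2ccccc2)cc1OCc1ccccc1
F6 | step 9 | tert-butyl (2R)-5,7-bis(benzyloxy)-4-oxo-2-[2-(5,7,3',4'-tetra-O-benzylluteolin-8-yl)-4,5-bis(tert-butyldimethylsilyloxy)phenyl]chromane-3-carboxylate (C3 not defined) | O=C1C(C(=O)OC(C)(C)C)[C@H](c2cc(O[Si](C)(C)C(C)(C)C)c(O[Si](C)(C)C(C)(C)C)cc2-c2c(OCc3ccccc3)cc(OCc3ccccc3)c3c(=O)cc(-c4ccc(OCc5ccccc5)c(OCc5ccccc5)c4)oc23)Oc2cc(OCc3ccccc3)cc(OCc3ccccc3)c21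
F7 | step 10 | (E)-1-[2,4-bis(benzyloxy)-6-hydroxyphenyl]-3-[2-(5,7,3',4'-tetra-O-benzylluteolin-8-yl)-4,5-bis(tert-butyldimethylsilyloxy)phenyl]prop-2-en-1-one | O=C(/C=C/c1cc(O[Si](C)(C)C(C)(C)C)c(O[Si](C)(C)C(C)(C)C)cc1-c1c(OCc2ccccc2)cc(OCc2ccccc2)c2c(=O)cc(-c3ccc(OCc4ccccc4)c(OCc4ccccc4)c3)oc12)c1c(O)cc(OCc2ccccc2)cc1OCc1ccccc1
F8 | step 10 | racemic 5,7-bis(benzyloxy)-2-[2-(5,7,3',4'-tetra-O-benzylluteolin-8-yl)-4,5-bis(tert-butyldimethylsilyloxy)phenyl]chroman-4-one | O=C1CC(c2cc(O[Si](C)(C)C(C)(C)C)c(O[Si](C)(C)C(C)(C)C)cc2-c2c(OCc3ccccc3)cc(OCc3ccccc3)c3c(=O)cc(-c4ccc(OCc5ccccc5)c(OCc5ccccc5)c4)oc23)Oc2cc(OCc3ccccc3)cc(OCc3ccccc3)c21
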